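J 29 mM; X 29.0 mM; time 8.0 min

- E.X and G and X.E.X together at 8.0 min, in percent of the J charged
- concentration of E in solution at 8.0 min, in percent of saturation

- a species is counted by the J in it: one E.E.X counts as two
- amounts and yields of E.X count G and X.E.X too
- given per volume of solution although it is solid: J, G
- at the start none of J is in solution
- E means what is dissolved; the solid is not counted in it
- run time (flask): 8.0 min

    X + E.X ⇌ X.E.X, settled at all times (K1 = 31 M⁻¹)
    J ⇌ E, rate k2*(cs2 - [E]) while solid is left; crystals form when [E] > cs2 (cs2 = 9.5 mM, k2 = 0.0029 s⁻¹)
    G ⇌ E.X, rate k3*(cs3 - [E.X]) while solid is left; crystals form when [E.X] > cs3 (cs3 = 10 mM, k3 = 0.20 s⁻¹)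
    E + E.X → E.E.X (k4 = 1.9 M⁻¹ s⁻¹)
    E + X → E.X (k5 = 0.69 M⁻¹ s⁻¹)

Solid J cannot enter solution faster than it enters an empty one, at 0.0029 s⁻¹ times its solubility of 9.5 mM. So I counted turnovers of the charge. That top rate, held for 8.0 min and set against the 29 mM charged, gave 0.456, the delivery number: the fraction of the charge that dissolving can hand over within the run. It stood below one, so I expected solid J to outlast the run and the yield to stay under that fraction.

One number was not enough. The solution does not stay empty: X as charged takes up E with a pseudo-first-order constant of 1.20 min⁻¹, faster than the 0.17 min⁻¹ at which dissolving refills it, and the half-life of E by that step alone, 0.58 min, is short against the run. I therefore put E at a low steady share of saturation, 12.7 %, which cut the delivery to 0.398 of the charge. The split stayed open, since E meeting E.X has a constant 2.75 times that of E meeting X. I committed only to a yield below that delivery.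

The forecast gave a yield of 21 % and dissolved E at 12.5 % of saturation, holding of E that “reaction with X and E.X removes it as quickly as it arrives”.

The flask gave a yield of 21.1 % and dissolved E at 12.6 % of saturation, with J at 59.6 % of the charge.

The neighbouring flask charged 12 mM of J and kept X at 29.0 mM. Its delivery number came to 1.10, above one, so in that flask the run allowed more than the charge. With the same charge of X I kept the same share of saturation, and the reckoned delivery became 0.960 of the charge. In that flask J ended at 2.46 %, E.E.X held 36.6 %, and the yield reached 51.0 %.

The rate constants are made up; what happens was integrated by code.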